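**Retrosynthetic overview**
1. The target comes from its bis(aryl benzyl ether) by hydrogenolysis. Each furofuran C–aryl centre is made by convex-face hydride reduction of an aryl lactol, which leaves the aryl group endo, so each is disconnected to an aryllithium plus a lactone carbonyl.
2. The second aryl is a cis-dihydrobenzofuranyl-lithium added to an endo-aryl furofuranone; the first is 4-benzyloxy-3-methoxyphenyllithium added to the C2-symmetric bis-lactone (3aS,6aS)-tetrahydrofuro[3,4-c]furan-1,4-dione.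
3. Key disconnection: the central C8–C8' bond of that bis-lactone, made by iodine(III)-mediated oxidative coupling of two molecules of a chiral N-(3-benzyloxypropanoyl)oxazolidinone (one as enolate, one as enolonium). It joins two α-carbons and sets both bridgehead centres.
4. The cis-dihydrobenzofuran comes from Rh(II)-carbenoid C–H insertion of an aryl diazoacetate, built from 4-bromo-2-iodo-6-methoxyphenol, O-benzylvanillyl alcohol and ethyl diazoacetate.
5. Ring order: dihydrobenzofuran (own branch); both lactone rings of the bis-lactone in one operation; then lactone to cyclic ether one ring at a time (guaiacyl side first, dihydrobenzofuranyl side second).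

Assumption: the SMILES is read literally. All four furofuran centres are S, which means both aryl groups are endo (each benzylic H cis to its bridgehead H), and the dihydrobenzofuran is (2S,3S), i.e. 2,3-cis; the route is built for exactly this isomer.

**Route**

Step 1
Reactants: 1 3-(benzyloxy)propanoic acid; 2 (S)-4-benzyloxazolidin-2-one
Product: 4 (S)-4-benzyl-3-[3-(benzyloxy)propanoyl]oxazolidin-2-one, via mixed pivalic anhydride 3 (not isolated)
Conditions: PivCl, Et3N, THF, −20 °C; then 2, LiCl, −20 °C → rt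
Reagents that add atoms: none
Why: Standard Evans N-acylation through the mixed pivalic anhydride (LiCl-assisted acyl transfer to the oxazolidinone); no new stereocentre.

Step 2
Reactants: 4 (S)-4-benzyl-3-[3-(benzyloxy)propanoyl]oxazolidin-2-one (2 equiv: two molecules of 4 are joined, one reacting as enolate 5 and one after oxidation to enolonium 6)
Product: 7 (4S,4'S)-3,3'-{(2S,3S)-2,3-bis[(benzyloxy)methyl]butanedioyl}bis(4-benzyloxazolidin-2-one), via lithium Z-enolate 5 (not isolated), via iodine(III) enolonium 6 (not isolated)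
Conditions: LDA (2.1 equiv for 2 equiv of 4), THF, −78 °C; then PhI(OAc)2 (1.0 equiv for 2 equiv of 4) in THF added dropwise, −78 → −30 °C; aq. NH4Cl
Reagents that add atoms: second molecule of imide 4 (it supplies the second half of the dimer), O=C(CCOCc1ccccc1)N1[C@@H](Cc2ccccc2)COC1=O
Why: Oxidative enolate homocoupling in which ligand exchange of one chelated Z-enolate 5 with PhI(OAc)2 gives the O-iodanyl enolonium 6, whose α-carbon is now electrophilic and is attacked by the α-carbon of a second enolate 5 with loss of PhI and acetate, so two normally nucleophilic α-carbons are joined and two molecules of 4 end up in 7; both α-carbons form the new bond on the face away from the C4-benzyl group, giving the like (2S,3S) C2-symmetric dimer as the matched product (the minor unlike isomer is removed by chromatography and cannot form a cis-fused bis-lactone), and −78 °C suppresses β-elimination of benzyloxide.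

Step 3
Reactants: 7 (4S,4'S)-3,3'-{(2S,3S)-2,3-bis[(benzyloxy)methyl]butanedioyl}bis(4-benzyloxazolidin-2-one)
Product: 9 (3aS,6aS)-tetrahydrofuro[3,4-c]furan-1,4-dione, via diol bis-imide 8 (not isolated)
Conditions: H2 (1 atm), 10% Pd/C, EtOAc, rt; filter; then p-TsOH (cat.), 50 °C
Reagents that add atoms: none
Why: Hydrogenolysis of the two benzyl ethers frees diol 8, and each hydroxyl then attacks the exocyclic imide carbonyl of the other arm (acid-catalysed 5-exo acyl transfer, lactonisation), expelling the recoverable auxiliary and closing both lactone rings at once without touching the two stereocentres.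

Step 4
Reactants: 9 (3aS,6aS)-tetrahydrofuro[3,4-c]furan-1,4-dione; 10 1-(benzyloxy)-4-bromo-2-methoxybenzene
Product: 13 (3aS,4S,6aS)-4-[4-(benzyloxy)-3-methoxyphenyl]tetrahydro-1H,3H-furo[3,4-c]furan-1-one (aryl endo), via aryllithium 11 (not isolated), via lithium hemiketalate 12 (not isolated)
Conditions: 10, n-BuLi, THF, −78 °C; add to 9 (2.5 equiv), THF, −78 °C; then Et3SiH, BF3·OEt2 (promoter), CH2Cl2, −78 → −40 °C; aq. NaHCO3
Reagents that add atoms: none
Why: Bromine–lithium exchange and 1,2-addition of the aryllithium to one lactone carbonyl (excess C2-symmetric 9 keeps double addition low and is recovered), then ionic hydrogenation (Et3SiH/BF3·OEt2) of the aryl-stabilised oxocarbenium ion with hydride delivered to the convex face of the cis-fused bicycle, which puts H exo and the aryl group endo and so sets C4 as S under kinetic control.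

Step 5
Reactants: 14 4-bromo-2-methoxyphenol
Product: 15 4-bromo-2-iodo-6-methoxyphenol
Conditions: NIS, p-TsOH (cat.), MeCN, 0 °C → rt
Reagents that add atoms: N-iodosuccinimide, O=C1CCC(=O)N1I
Why: Electrophilic aromatic iodination at the only free position ortho to the strongly activating OH (para is blocked by Br); no stereocentre.

Step 6
Reactants: 15 4-bromo-2-iodo-6-methoxyphenol; 16 [4-(benzyloxy)-3-methoxyphenyl]methanol
Product: 17 2-{[4-(benzyloxy)-3-methoxyphenyl]methoxy}-5-bromo-1-iodo-3-methoxybenzene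
Conditions: PPh3, DIAD, THF, 0 °C → rt
Reagents that add atoms: none
Why: Mitsunobu etherification of the acidic, hindered halophenol with a primary benzylic alcohol under neutral conditions; no stereocentre.

Step 7
Reactants: 17 2-{[4-(benzyloxy)-3-methoxyphenyl]methoxy}-5-bromo-1-iodo-3-methoxybenzene; 18 ethyl diazoacetate
Product: 19 ethyl 2-(2-{[4-(benzyloxy)-3-methoxyphenyl]methoxy}-5-bromo-3-methoxyphenyl)-2-diazoacetate
Conditions: Pd(PPh3)4 (5 mol %), Ag2CO3 (0.5 equiv), Et3N, toluene, rt
Reagents that add atoms: none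
Why: Pd(0)-catalysed cross-coupling of the aryl iodide with the C–H bond of the diazoester (oxidative addition at C–I in preference to C–Br, silver-assisted deprotonation, reductive elimination with the diazo group retained); no stereocentre.

Step 8
Reactants: 19 ethyl 2-(2-{[4-(benzyloxy)-3-methoxyphenyl]methoxy}-5-bromo-3-methoxyphenyl)-2-diazoacetate
Product: 20 ethyl (2S,3R)-2-[4-(benzyloxy)-3-methoxyphenyl]-5-bromo-7-methoxy-2,3-dihydro-1-benzofuran-3-carboxylate (2,3-cis)
Conditions: Rh2(R-PTTL)4 (1 mol %), toluene, −60 °C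
Reagents that add atoms: none
Why: Rh(II)-carbenoid intramolecular 1,5 C–H insertion into the ether-activated benzylic C–H bond, which is kinetically cis-selective and enantioselective for aryl diazoacetates with phthaloyl-tert-leucinate catalysts; the R catalyst is chosen, from recalled precedent for this catalyst class, to give the (2S,3R) cis ester (the S catalyst gives the antipode).

Step 9
Reactants: 20 ethyl (2S,3R)-2-[4-(benzyloxy)-3-methoxyphenyl]-5-bromo-7-methoxy-2,3-dihydro-1-benzofuran-3-carboxylate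
Product: 21 {(2S,3S)-2-[4-(benzyloxy)-3-methoxyphenyl]-5-bromo-7-methoxy-2,3-dihydro-1-benzofuran-3-yl}methanol (2,3-cis)
Conditions: DIBAL-H (3 equiv), CH2Cl2, −78 → −20 °C; Rochelle salt
Reagents that add atoms: none
Why: DIBAL-H ester reduction at low temperature under non-basic conditions, so the epimerisable C3 centre keeps its cis geometry (3R becomes 3S only through the change in CIP priorities).

Step 10
Reactants: 21 {(2S,3S)-2-[4-(benzyloxy)-3-methoxyphenyl]-5-bromo-7-methoxy-2,3-dihydro-1-benzofuran-3-yl}methanol; 13 (3aS,4S,6aS)-4-[4-(benzyloxy)-3-methoxyphenyl]tetrahydro-1H,3H-furo[3,4-c]furan-1-one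
Product: 24 {(2S,3S)-2-[4-(benzyloxy)-3-methoxyphenyl]-5-{(1S,3aS,4S,6aS)-4-[4-(benzyloxy)-3-methoxyphenyl]tetrahydro-1H,3H-furo[3,4-c]furan-1-yl}-7-methoxy-2,3-dihydro-1-benzofuran-3-yl}methanol, via dilithio aryl alkoxide 22 (not isolated), via dilithium hemiketalate 23 (not isolated)
Conditions: 21, n-BuLi (2.05 equiv), THF, −78 °C; 13 (1.2 equiv), −78 °C; then Et3SiH, BF3·OEt2 (promoter), CH2Cl2, −78 → −40 °C; cold aq. NaHCO3
Reagents that add atoms: none
Why: Deprotonation of the hydroxyl then bromine–lithium exchange gives an alkoxide-protected aryllithium that adds to the lactone carbonyl of 13, and ionic hydrogenation of the resulting aryl lactol again delivers hydride to the convex face so the second aryl group also ends endo (new C1 centre S), while the low temperature and cold basic quench keep the acid-labile endo benzylic ethers and the cis-dihydrobenzofuran from epimerising.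

Step 11
Reactants: 24 the bis(aryl benzyl ether) from step 10
Product: 25 4-[(2S,3S)-3-(hydroxymethyl)-5-[(1S,3aS,4S,6aS)-4-(4-hydroxy-3-methoxyphenyl)tetrahydro-1H,3H-furo[3,4-c]furan-1-yl]-7-methoxy-2,3-dihydro-1-benzofuran-2-yl]-2-methoxyphenol (target)
Conditions: H2 (1 atm), 10% Pd/C, EtOAc, rt, stopped at full conversion
Reagents that add atoms: none
Why: Hydrogenolysis of the two aryl benzyl ethers under neutral conditions is much faster than cleavage of the dialkyl benzylic ethers of the furofuran or of the dihydrobenzofuran C2–O bond, and no stereocentre is touched.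

**Compound list**
1 | 3-(benzyloxy)propanoic acid | OC(=O)CCOCc1ccccc1 | starting material
2 | (S)-4-benzyloxazolidin-2-one | O=C1OC[C@H](Cc2ccccc2)N1 | starting material
3 | 3-(benzyloxy)propanoic pivalic anhydride | CC(C)(C)C(=O)OC(=O)CCOCc1ccccc1 | intermediate
4 | (S)-4-benzyl-3-[3-(benzyloxy)propanoyl]oxazolidin-2-one | O=C(CCOCc1ccccc1)N1[C@@H](Cc2ccccc2)COC1=O | intermediate
5 | lithium (Z)-enolate of 4 | [Li+].[O-]/C(=C\COCc1ccccc1)N1[C@@H](Cc2ccccc2)COC1=O | intermediate
6 | iodine(III) enolonium from 5: (Z)-O-[acetoxy(phenyl)-λ3-iodanyl] enol of 4 | CC(=O)OI(c1ccccc1)O/C(=C\COCc1ccccc1)N1[C@@H](Cc2ccccc2)COC1=O | intermediate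
7 | (4S,4'S)-3,3'-{(2S,3S)-2,3-bis[(benzyloxy)methyl]butanedioyl}bis(4-benzyloxazolidin-2-one) | O=C([C@H](COCc1ccccc1)[C@@H](COCc1ccccc1)C(=O)N1[C@@H](Cc2ccccc2)COC1=O)N1[C@@H](Cc2ccccc2)COC1=O | intermediate
8 | (4S,4'S)-3,3'-[(2S,3S)-2,3-bis(hydroxymethyl)butanedioyl]bis(4-benzyloxazolidin-2-one) | O=C([C@H](CO)[C@@H](CO)C(=O)N1[C@@H](Cc2ccccc2)COC1=O)N1[C@@H](Cc2ccccc2)COC1=O | intermediate
9 | (3aS,6aS)-tetrahydrofuro[3,4-c]furan-1,4-dione (cis-fused, C2-symmetric) | O=C1OC[C@@H]2[C@H]1COC2=O | intermediate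
10 | 1-(benzyloxy)-4-bromo-2-methoxybenzene | COc1cc(Br)ccc1OCc1ccccc1 | starting material
11 | [4-(benzyloxy)-3-methoxyphenyl]lithium | [Li]c1ccc(OCc2ccccc2)c(OC)c1 | intermediate
12 | lithium (3aS,6aS)-4-[4-(benzyloxy)-3-methoxyphenyl]-1-oxotetrahydro-1H,3H-furo[3,4-c]furan-4-olate (C4 epimers) | [Li]OC1(c2ccc(OCc3ccccc3)c(OC)c2)OC[C@@H]2[C@H]1COC2=O | intermediate
13 | (3aS,4S,6aS)-4-[4-(benzyloxy)-3-methoxyphenyl]tetrahydro-1H,3H-furo[3,4-c]furan-1-one (aryl endo) | COc1cc([C@H]2OC[C@@H]3[C@H]2COC3=O)ccc1OCc1ccccc1 | intermediate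
14 | 4-bromo-2-methoxyphenol | COc1cc(Br)ccc1O | starting material
15 | 4-bromo-2-iodo-6-methoxyphenol | COc1cc(Br)cc(I)c1O | intermediate
16 | [4-(benzyloxy)-3-methoxyphenyl]methanol | COc1cc(CO)ccc1OCc1ccccc1 | starting material
17 | 2-{[4-(benzyloxy)-3-methoxyphenyl]methoxy}-5-bromo-1-iodo-3-methoxybenzene | COc1cc(COc2c(I)cc(Br)cc2OC)ccc1OCc1ccccc1 | intermediate
18 | ethyl diazoacetate | CCOC(=O)C=[N+]=[N-] | starting material
19 | ethyl 2-(2-{[4-(benzyloxy)-3-methoxyphenyl]methoxy}-5-bromo-3-methoxyphenyl)-2-diazoacetate | CCOC(=O)C(=[N+]=[N-])c1cc(Br)cc(OC)c1OCc1ccc(OCc2ccccc2)c(OC)c1 | intermediate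
20 | ethyl (2S,3R)-2-[4-(benzyloxy)-3-methoxyphenyl]-5-bromo-7-methoxy-2,3-dihydro-1-benzofuran-3-carboxylate (cis) | Brc1cc(OC)c2c(c1)[C@@H](C(=O)OCC)[C@@H](c1ccc(OCc3ccccc3)c(OC)c1)O2 | intermediate
21 | {(2S,3S)-2-[4-(benzyloxy)-3-methoxyphenyl]-5-bromo-7-methoxy-2,3-dihydro-1-benzofuran-3-yl}methanol (cis) | Brc1cc(OC)c2c(c1)[C@@H](CO)[C@@H](c1ccc(OCc3ccccc3)c(OC)c1)O2 | intermediate
22 | lithium alkoxide/C5-aryllithium derived from 21 | [Li]c1cc(OC)c2c(c1)[C@@H](CO[Li])[C@@H](c1ccc(OCc3ccccc3)c(OC)c1)O2 | intermediate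
23 | dilithium salt of the aryl lactol from 22 and 13 (lactol carbon epimers) | COc1cc([C@H]2OC[C@@H]3[C@H]2COC3(O[Li])c2cc(OC)c3c(c2)[C@@H](CO[Li])[C@@H](c2ccc(OCc4ccccc4)c(OC)c2)O3)ccc1OCc1ccccc1 | intermediate
24 | {(2S,3S)-2-[4-(benzyloxy)-3-methoxyphenyl]-5-{(1S,3aS,4S,6aS)-4-[4-(benzyloxy)-3-methoxyphenyl]tetrahydro-1H,3H-furo[3,4-c]furan-1-yl}-7-methoxy-2,3-dihydro-1-benzofuran-3-yl}methanol | COc1cc([C@H]2OC[C@@H]3[C@H]2CO[C@@H]3c2cc(OC)c3c(c2)[C@@H](CO)[C@@H](c2ccc(OCc4ccccc4)c(OC)c2)O3)ccc1OCc1ccccc1 | intermediate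
25 | 4-[(2S,3S)-3-(hydroxymethyl)-5-[(1S,3aS,4S,6aS)-4-(4-hydroxy-3-methoxyphenyl)tetrahydro-1H,3H-furo[3,4-c]furan-1-yl]-7-methoxy-2,3-dihydro-1-benzofuran-2-yl]-2-methoxyphenol | COc1cc([C@H]2OC[C@@H]3[C@H]2CO[C@@H]3c2cc(OC)c3c(c2)[C@@H](CO)[C@@H](c2ccc(O)c(OC)c2)O3)ccc1O | target

**Totals**
Total step count: 11. Longest linear sequence: 7 steps (14 → 15 → 17 → 19 → 20 → 21 → 24 → 25); the bis-lactone branch (1 → 4 → 7 → 9 → 13 → 24 → 25) is 6.

**Three steps most likely to fail**

Step 10 is the most exposed. The dilithio reagent 22 may be poorly soluble or may enolise 13, and the one-pot BF3 reduction could let the cis-dihydrobenzofuran or an endo aryl ether leak to the more stable isomer. The fallback uses a protected mono-anion and an isolated lactol. Compound 21 is silylated (TBSCl, imidazole, DMF) to {(2S,3S)-2-[4-(benzyloxy)-3-methoxyphenyl]-5-bromo-7-methoxy-2,3-dihydro-1-benzofuran-3-yl}methyl tert-butyldimethylsilyl ether F7. Bromine–lithium exchange (n-BuLi, THF, −78 °C) gives the corresponding C5-aryllithium F8, which is added to 13 and quenched with AcOH to give the isolated aryl lactol F9. This is reduced in pure CH2Cl2 at −78 °C (Et3SiH, BF3·OEt2) to the silyl ether of 24 F10, and TBAF/AcOH (THF, 0 °C) returns to the route at 24. The fallback sets out from 21 (with 13) and comes back at 24.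

Step 2, the key coupling, may suffer β-elimination of benzyloxide from enolate 5, acetoxylation by the iodane, or a poor like:unlike ratio. The fallback makes the same bond stepwise from a pre-formed chiral α-electrophile. O-Benzyl-D-serine is diazotised with retention (NaNO2, aq. H2SO4) to (R)-3-(benzyloxy)-2-hydroxypropanoic acid F1, esterified (MeOH, cat. H2SO4) to methyl (R)-3-(benzyloxy)-2-hydroxypropanoate F2, and triflated (Tf2O, 2,6-lutidine, CH2Cl2, −78 °C) to methyl (R)-3-(benzyloxy)-2-{[(trifluoromethyl)sulfonyl]oxy}propanoate F3. Enolate 5 (from one equivalent of 4 with LDA, THF, −78 °C) displaces the triflate with inversion, while the auxiliary controls the enolate face, giving methyl (2S,3S)-4-[(S)-4-benzyl-2-oxooxazolidin-3-yl]-2,3-bis[(benzyloxy)methyl]-4-oxobutanoate F4. Hydrogenolysis (H2, Pd/C, EtOAc) gives methyl (2S,3S)-4-[(S)-4-benzyl-2-oxooxazolidin-3-yl]-2,3-bis(hydroxymethyl)-4-oxobutanoate F5, which lactonises twice on warming with catalytic p-TsOH to give 9. The fallback sets out from 4 and comes back at 9.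

Step 7 may give low conversion on the ortho-alkoxy aryl iodide or lose the diazo partner to carbene dimerisation. The fallback installs the acetate first and the diazo group second. Negishi–Reformatsky coupling of 17 with commercial (2-ethoxy-2-oxoethyl)zinc bromide (Pd2(dba)3, XPhos, THF, rt, selective for C–I) gives ethyl 2-(2-{[4-(benzyloxy)-3-methoxyphenyl]methoxy}-5-bromo-3-methoxyphenyl)acetate F6. Regitz diazo transfer (p-ABSA, DBU, MeCN, 0 °C) then gives 19. The fallback sets out from 17 and comes back at 19.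

**Further compounds**
F1 | step 2 | (R)-3-(benzyloxy)-2-hydroxypropanoic acid | OC(=O)[C@@H](COCc1ccccc1)O
F2 | step 2 | methyl (R)-3-(benzyloxy)-2-hydroxypropanoate | COC(=O)[C@@H](COCc1ccccc1)O
F3 | step 2 | methyl (R)-3-(benzyloxy)-2-{[(trifluoromethyl)sulfonyl]oxy}propanoate | COC(=O)[C@@H](COCc1ccccc1)OS(=O)(=O)C(F)(F)F
F4 | step 2 | methyl (2S,3S)-4-[(S)-4-benzyl-2-oxooxazolidin-3-yl]-2,3-bis[(benzyloxy)methyl]-4-oxobutanoate | COC(=O)[C@H](COCc1ccccc1)[C@@H](COCc1ccccc1)C(=O)N1[C@@H](Cc2ccccc2)COC1=O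
F5 | step 2 | methyl (2S,3S)-4-[(S)-4-benzyl-2-oxooxazolidin-3-yl]-2,3-bis(hydroxymethyl)-4-oxobutanoate | COC(=O)[C@H](CO)[C@@H](CO)C(=O)N1[C@@H](Cc2ccccc2)COC1=O
F6 | step 7 | ethyl 2-(2-{[4-(benzyloxy)-3-methoxyphenyl]methoxy}-5-bromo-3-methoxyphenyl)acetate | CCOC(=O)Cc1cc(Br)cc(OC)c1OCc1ccc(OCc2ccccc2)c(OC)c1
F7 | step 10 | {(2S,3S)-2-[4-(benzyloxy)-3-methoxyphenyl]-5-bromo-7-methoxy-2,3-dihydro-1-benzofuran-3-yl}methyl tert-butyldimethylsilyl ether | Brc1cc(OC)c2c(c1)[C@@H](CO[Si](C)(C)C(C)(C)C)[C@@H](c1ccc(OCc3ccccc3)c(OC)c1)O2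
F8 | step 10 | C5-aryllithium derived from F7 | [Li]c1cc(OC)c2c(c1)[C@@H](CO[Si](C)(C)C(C)(C)C)[C@@H](c1ccc(OCc3ccccc3)c(OC)c1)O2
F9 | step 10 | aryl lactol from F8 and 13 (lactol carbon epimers) | COc1cc([C@H]2OC[C@@H]3[C@H]2COC3(O)c2cc(OC)c3c(c2)[C@@H](CO[Si](C)(C)C(C)(C)C)[C@@H](c2ccc(OCc4ccccc4)c(OC)c2)O3)ccc1OCc1ccccc1
F10 | step 10 | tert-butyldimethylsilyl ether of 24 | COc1cc([C@H]2OC[C@@H]3[C@H]2CO[C@@H]3c2cc(OC)c3c(c2)[C@@H](CO[Si](C)(C)C(C)(C)C)[C@@H](c2ccc(OCc4ccccc4)c(OC)c2)O3)ccc1OCc1ccccc1
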